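We come to these flasks from a neighbour of zeta, the same charge held at −50 °C, and we return to it at the end.

the same everywhere: substrate 0.30 M; reagent 0.450 M; time 20 h
- zeta: temperature −25 °C
- beta: temperature 25 °C
- gamma: temperature 0 °C
- alpha: at 25 °C until 4.0 h, from then on at −25 °C

    target → over-reaction product (k1 = 0.017 h⁻¹, Ea1 = 97.0 kJ mol⁻¹)
    substrate + reagent → isomer of the product (k2 = 0.048 M⁻¹ h⁻¹, Ea2 = 70.0 kJ mol⁻¹)
    crystals ⇌ target, rate k3*(cs3 - [target]) while solid is left; crystals form when [target] > cs3 (cs3 = 0.13 M, k3 = 1.3 h⁻¹)
    substrate + reagent → target (k4 = 0.098 M⁻¹ h⁻¹, Ea4 = 61.0 kJ mol⁻¹)
    2 reagent → homo dimer (k5 = 0.33 M⁻¹ h⁻¹, Ea5 = 78.0 kJ mol⁻¹)
    (constants at 25 °C)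

- for target the crystals are counted in
- a doubled species enters its step squared and goes two at a time
- as a solid, counted per litre of solution: crystals
- constants are those at 25 °C; use the activation energies for any other temperature

- which flask leads in share of target in all that became target or isomer of the product or over-reaction product ("all alike" within 1.5 percentage points) (zeta / beta / gamma / alpha / all alike)
- share of target in all that became target or isomer of the product or over-reaction product, zeta
- share of target in all that became target or isomer of the product or over-reaction product, beta
- share of target in all that became target or isomer of the product or over-reaction product, gamma
- share of target in all that became target or isomer of the product or over-reaction product, alpha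

Substrate and reagent make target and isomer of the product by steps with the same rate law, so at a given temperature the two come in the ratio of their constants, whatever the concentrations. That ratio is the selectivity factor. In beta, at 25 °C, it gives 67.1% for the split, the constant of the target step over the sum of the constants of the target and isomer steps at the flask's temperature. Over-reaction product stays in the count, so the share asked for is the split times the fraction of target left.

We reckon with that fraction left, using beta's two extremes. Suppose beta made its product at the very end: nothing has aged, and the share equals the split. Suppose it made its product at the very start: the fraction left is 71.2%, and the share is 47.8%. The real flask lies between these. For a figure of our own we need a time of making, and as a simple estimate we take one loss of reagent: its first half-life by dimerisation is 3.37 h, shorter than the 20 h of the run. If we let reagent fall by that step by itself, the midpoint of the making comes at 5.50 h. Product of that age has 78.2% left, and our share for beta is 52.5%.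

In the cold the two extremes close up. In gamma they are 74.0% and 73.3%, and in zeta both print as 80.9%. Alpha, counted as making its product in the warm hours, lies between 62.7% and 67.1%. So we put zeta first.

The forecast named zeta, with 80.9% for zeta, 52.5% for beta, 73.6% for gamma and 64.7% for alpha, noting that “over-reaction is negligible in the cold”.

The simulation gives 80.9% for zeta, 53.0% for beta, 73.6% for gamma and 64.7% for alpha, so zeta leads and the forecast stands.

Beta's reading against its split means a fraction left of 79.0%. Beta reads 53.0% at 20 h and 3.40% at 200 h, and the later hour is the main reason for that fall, while zeta at 200 h reads 80.9%, still its split. At −50 °C the split is 87.4%, and the neighbour flask computes to 87.4%, with substrate at >99.9% of its charge.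

The rate constants were chosen freely; the run is a simulation.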